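**Plan**

- Numbering: trione ring C1 (acyl), C2 (enol), C3 (CH3, prenyl), C4, C5 (spiro), C6; cyclohexane C5–C7–C8–C9–C13–C14; cyclopentane C8–C12–C11–C10–C9. If C7 is bonded to C14 instead of both going to C5, then C8, C9, C12 and C13 with their CH3/OH groups form a C2-symmetric cis-bicyclo[3.3.0]octane (C8↔C9, C12↔C13).
- Retrosynthetic cuts, in order: C3–CH3; C1–acyl; C1–C6 (Claisen); C2–C3 and C3–C4; C5–C7 and C5–C14 (malonate); C7 and C14 rejoined as an alkene; C12–CH3 and C13–CH3 (key step); diquinane back to 1,5-cyclooctadiene.
- Forward: both five-membered rings arise at once from cyclooctadiene; ozone later cuts C7=C14; a malonate closes the cyclohexane at C5; a lactone to O12 tells the two carboxyls apart; the trione ring closes last by intramolecular Claisen condensation.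
- Stereochemistry: C8/C9 from a lipase resolution; C12/C13 from convex-face methyl addition; C5 from the lactone (the carboxyl cis to the C12–O bond becomes C6); C3 from methylation of the ring enolate on the face cis to C7; the side-chain centre from (S)-2-methylbutanoic acid.

Key step: step 5

Assumption 1: the lipase follows the usual size rule for secondary alcohols and cleaves the (2R,6R)-acetates first; if it prefers the antipode, the recovered diacetate is the enantiomer shown for 2 and is methanolysed to 3 instead.
Assumption 2: of the two lactones that the carboxyl cis to the hydroxyls can form, the six-membered one to O12 is taken as the resting form; the five-membered one to O13 would engage the same carboxyl and lead to the same trione 25.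

Step 1
Reactants: 1 (1Z,5Z)-cycloocta-1,5-diene
Product: 2 rac-endo,endo-cis-bicyclo[3.3.0]octane-2,6-diyl diacetate
Conditions: Pd(OAc)2 (cat.), Pb(OAc)4, AcOH, rt
Reagents that add atoms: lead tetraacetate, CC(=O)O[Pb](OC(C)=O)(OC(C)=O)OC(C)=O
Why: Pd-catalysed oxidative transannular cyclisation of a 1,5-diene (anti-acetoxypalladation, syn insertion of the second alkene, oxidative C–OAc formation with inversion) should give the cis-fused diquinane with both acetoxy groups endo, as a racemate.

Step 2
Reactants: 2 rac-endo,endo-cis-bicyclo[3.3.0]octane-2,6-diyl diacetate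
Product: 3 (1S,2R,5S,6R)-cis-bicyclo[3.3.0]octane-2,6-diol (endo,endo)
Conditions: immobilised Candida antarctica lipase B, phosphate buffer pH 7/MTBE, 30 °C, to about half conversion
Reagents that add atoms: none
Why: Lipase-catalysed kinetic resolution by enantioselective hydrolysis, in which the (2R,6R)-acetates are cleaved in two consecutive selective events so the diol should be highly enriched, while the mirror-image diacetate stays behind and is removed by chromatography.

Step 3
Reactants: 3 (1S,2R,5S,6R)-cis-bicyclo[3.3.0]octane-2,6-diol
Product: 4 (1S,5S)-cis-bicyclo[3.3.0]octane-2,6-dione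
Conditions: TEMPO (cat.), NaOCl, KBr, NaHCO3, CH2Cl2/H2O, 0 °C
Reagents that add atoms: none
Why: Anelli oxidation of both secondary alcohols; the ring-fusion centres cannot epimerise to the strained trans-diquinane, so C8 and C9 keep their configuration.

Step 4
Reactants: 4 (1S,5S)-cis-bicyclo[3.3.0]octane-2,6-dione
Product: 6 (1S,5S)-cis-bicyclo[3.3.0]oct-3-ene-2,6-dione (C13 enone with C14=C7; C12 ketone), via mono-trimethylsilyl enol ether 5 (not isolated)
Conditions: LDA (1.0 equiv), TMSCl, THF, −78 °C; then Pd(OAc)2 (cat.), O2, DMSO, rt
Reagents that add atoms: none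
Why: Saegusa–Ito oxidation, in which kinetic deprotonation at the C14 methylene (not the C9 bridgehead) fixes the alkene position; since 4 is C2-symmetric either carbonyl gives the same mono-enone, and the statistical by-products (dienedione, unreacted 4 for recycling) are separated.

Step 5
Reactants: 6 (1S,5S)-cis-bicyclo[3.3.0]oct-3-ene-2,6-dione; 7 methylmagnesium bromide
Product: 9 (1S,2R,5S,6R)-2,6-dimethyl-cis-bicyclo[3.3.0]oct-3-ene-2,6-diol (both CH3 exo; both OH endo), via methylcerium dichloride 8 (not isolated)
Conditions: anhydrous CeCl3 (3.5 equiv), 7 (3.5 equiv; two are incorporated), THF, −78 °C, 1 h; add 6, −78 → −40 °C; aq. NH4Cl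
Reagents that add atoms: methylmagnesium bromide (second equivalent of 7), C[Mg]Br
Why: Transmetalation of 7 to CeCl3 gives the hard, weakly basic methylcerium species 8, two equivalents of which add to the carbonyl carbons C12 and C13, forming the C12–CH3 and C13–CH3 bonds and, after work-up, both tertiary alcohols. The closest known reaction type is organocerium (Grignard–CeCl3) 1,2-addition to easily enolised ketones and to enones, including cis-fused bicyclo[3.3.0]octanones, where exo attack is the rule. No ring is closed. Both new stereocentres are set by the cup shape of the cis-fused diquinane: each carbonyl is open only on the convex face, the side of the bridgehead hydrogens, so each methyl ends cis to its neighbouring bridgehead hydrogen (8-H for C12, 9-H for C13) and each hydroxyl ends endo; the two additions are related by the C2 axis of the parent dione and so have the same sense. The step needs 1,2- rather than 1,4-addition at the C13 enone and addition rather than deprotonation at C8 (α to the C12 ketone and γ to the enone); the oxophilic, low-basicity cerium reagent should secure both, and the fold of the substrate the facial selectivity. The surviving C7=C14 alkene is untouched and marks the bond to be cut next.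

Step 6
Reactants: 9 (1S,2R,5S,6R)-2,6-dimethyl-cis-bicyclo[3.3.0]oct-3-ene-2,6-diol
Product: 11 tetraol (C7–OH and C14–OH primary; C12–OH and C13–OH tertiary; configuration of 9), via dialdehyde 10 (not isolated)
Conditions: O3, CH2Cl2/MeOH, −78 °C; then NaBH4, −78 → 0 °C
Reagents that add atoms: ozone, [O-][O+]=O
Why: Ozonolysis with reductive (borohydride) work-up cuts the only alkene, C7=C14, and delivers both termini as primary alcohols without touching a stereocentre.

Step 7
Reactants: 11 tetraol
Product: 13 epoxy diol (C13–O–C14 oxirane; C7–OH and C12–OH free), via C14 monotosylate 12 (not isolated)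
Conditions: Bu2SnO (cat.), TsCl (1 equiv), Et3N, CH2Cl2, 0 °C → rt; then K2CO3, MeOH, rt
Reagents that add atoms: none
Why: Tin-catalysed regioselective sulfonylation activates only the primary hydroxyl of the 1,2-diol through its five-membered stannylene acetal, and carbonate then closes the oxirane by 3-exo-tet Williamson displacement with the C13–O bond, and so the C13 configuration, retained.

Step 8
Reactants: 13 epoxy diol
Product: 14 iodo epoxide (C7–I; C12–OH free)
Conditions: I2, PPh3, imidazole, CH2Cl2, 0 °C
Reagents that add atoms: iodine, II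
Why: Appel iodination (Garegg–Samuelsson conditions) converts the primary C7 alcohol only; tertiary alcohols and oxiranes are known to survive these buffered conditions, as in the routine conversion of epoxy alcohols to epoxy iodides.

Step 9
Reactants: 14 iodo epoxide; 15 dibenzyl malonate
Product: 18 δ-lactone benzyl ester (spiro C5 carrying a benzyl ester and a lactone carbonyl bonded to O12; C13–OH free), via C7-alkylated malonate 16 (not isolated), via spiro hydroxy diester 17 (not isolated)
Conditions: NaH (1.0 equiv), 15 (1.1 equiv), THF/DMPU, 0 °C → rt; then NaH (1.0 equiv), 65 °C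
Reagents that add atoms: none
Why: Malonic ester synthesis in two stages, SN2 at the C7 iodide at room temperature and then, on heating with base limited to the malonate C–H so that the C12 hydroxyl stays protonated, intramolecular oxirane opening at the unsubstituted carbon C14 (the only SN2-accessible one, as in epoxide-opening cyclisations of stabilised carbanions) to close the cyclohexane, after which the carboxyl on the face of the C12–O and C13–O bonds lactonises, and since only that carboxyl can reach either oxygen this fixes C5.

Step 10
Reactants: 18 δ-lactone benzyl ester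
Product: 19 lactone acid (free CO2H on the face opposite to the lactone)
Conditions: H2 (1 atm), Pd/C, EtOAc, rt
Reagents that add atoms: none
Why: Hydrogenolysis of the benzyl ester frees the second carboxyl without opening the lactone, and no alkene is present at this stage.

Step 11
Reactants: 19 lactone acid
Product: 20 S-(2-pyridyl) thioester of 19
Conditions: 2,2'-dipyridyl disulfide, PPh3, CH2Cl2, rt
Reagents that add atoms: 2,2'-dipyridyl disulfide, c1ccc(SSc2ccccn2)nc1
Why: Mukaiyama redox condensation activates the hindered acid under neutral conditions that leave the tertiary alcohol and the lactone alone, which acid chloride formation would not.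

Step 12
Reactants: 20 S-(2-pyridyl) thioester; 21 5-bromo-2-methylpent-2-ene
Product: 23 4-methylpent-3-enyl ketone (C4=O; its α-CH2 is C3 and already carries the prenyl unit), via homoprenyl Grignard reagent 22 (not isolated)
Conditions: 21, Mg, THF, rt; then 20, THF, −78 °C (2.2 equiv of 22)
Reagents that add atoms: none
Why: Mukaiyama ketone synthesis, in which the Grignard reagent adds to the magnesium-chelated pyridyl thioester at −78 °C far faster than to the lactone and the chelated tetrahedral intermediate blocks over-addition; one equivalent is spent on the C13 hydroxyl.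

Step 13
Reactants: 23 4-methylpent-3-enyl ketone
Product: 24 1,3-diketone (C1H3–C2(=O)–C3H(prenyl)–C4(=O)–C5; lactone intact)
Conditions: MgBr2·OEt2, i-Pr2NEt, 1-acetylbenzotriazole, CH2Cl2, rt
Reagents that add atoms: 1-acetylbenzotriazole, CC(=O)n1nnc2ccccc12
Why: Soft-enolisation C-acylation with an N-acylbenzotriazole acetylates the only enolisable α-carbon, C3, to the 2-substituted 1,3-diketone; C3 remains epimerisable and is set in step 16.

Step 14
Reactants: 24 1,3-diketone
Product: 25 spiro-trione (C1H2; C3H(prenyl); C12–OH and C13–OH free)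
Conditions: LDA (4 equiv), THF, −78 → 0 °C; aq. HCl to pH 3
Reagents that add atoms: none
Why: Intramolecular Claisen (Dieckmann-type) condensation of the 1,3-diketone dianion, whose terminal C1 carbanion attacks the lactone carbonyl C6 in a 6-exo-trig closure and expels the C12 alkoxide, with the trione enolate as thermodynamic sink; C6 therefore stays on the face of the hydroxyls, as C5 requires.

Step 15
Reactants: 25 spiro-trione; 26 (S)-2-methylbutanoic acid
Product: 28 1-[(S)-2-methylbutanoyl] spiro-trione (C3–H still present), via enol ester 27 (not isolated)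
Conditions: 26, DCC, DMAP, CH2Cl2, 0 °C → rt
Reagents that add atoms: none
Why: Steglich O-acylation followed by DMAP-mediated O→C acyl shift, the standard C-acylation of cyclic 1,3-diones and syncarpic-acid-type triones, places the acyl group on C1, the only carbon that gives an enolised β-triketone; the hindered tertiary alcohols should not be esterified, and carbodiimide activation avoids the ketene pathway that would racemise the acid.

Step 16
Reactants: 28 1-[(S)-2-methylbutanoyl] spiro-trione
Product: 29 target
Conditions: NaOMe, MeI (1.1 equiv), MeOH, 0 °C → rt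
Reagents that add atoms: iodomethane, CI
Why: C-Methylation of the acylphloroglucinol-type enolate in a protic medium (the classical route to syncarpic-acid and lupulone-type triketones) can only occur at C3, and MeI should enter on the face of the trione ring cis to C7, away from the C13 methyl that lies on the C14 side of the C4 carbonyl, which places CH3 cis to C7 and prenyl cis to C14 as in the target.

**Compound list**

1 | (1Z,5Z)-cycloocta-1,5-diene | C1C/C=C\CC/C=C\1 | starting material
2 | rac-endo,endo-cis-bicyclo[3.3.0]octane-2,6-diyl diacetate (racemate; SMILES shows the enantiomer carried on) | C1C[C@H]2[C@H](CC[C@H]2OC(C)=O)[C@@H]1OC(C)=O | intermediate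
3 | (1S,2R,5S,6R)-cis-bicyclo[3.3.0]octane-2,6-diol | C1C[C@H]2[C@H](CC[C@H]2O)[C@@H]1O | intermediate
4 | (1S,5S)-cis-bicyclo[3.3.0]octane-2,6-dione | C1C[C@H]2[C@H](CCC2=O)C1=O | intermediate
5 | mono-trimethylsilyl enol ether of 4 (C13–OSiMe3, C13=C14) | C[Si](C)(C)OC1=CC[C@H]2[C@@H]1CCC2=O | intermediate (not isolated)
6 | (1S,5S)-cis-bicyclo[3.3.0]oct-3-ene-2,6-dione | C1=C[C@H]2[C@H](CCC2=O)C1=O | intermediate
7 | methylmagnesium bromide | C[Mg]Br | starting material
8 | methylcerium dichloride | C[Ce](Cl)Cl | intermediate (not isolated)
9 | (1S,2R,5S,6R)-2,6-dimethyl-cis-bicyclo[3.3.0]oct-3-ene-2,6-diol | C1=C[C@H]2[C@H](CC[C@@]2(C)O)[C@]1(C)O | intermediate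
10 | dialdehyde from cleavage of C7=C14 | O=C[C@H]1[C@H](CC[C@@]1(C)O)[C@](C=O)(C)O | intermediate (not isolated)
11 | tetraol (C7–OH, C14–OH primary; C12–OH, C13–OH tertiary) | OC[C@H]1[C@H](CC[C@@]1(C)O)[C@](CO)(C)O | intermediate
12 | C14 mono-p-toluenesulfonate of 11 | OC[C@H]1[C@H](CC[C@@]1(C)O)[C@](COS(=O)(=O)c2ccc(C)cc2)(C)O | intermediate (not isolated)
13 | epoxy diol (C13–O–C14 oxirane) | OC[C@H]1[C@H](CC[C@@]1(C)O)[C@@]2(C)CO2 | intermediate
14 | iodo epoxide (C7–I) | IC[C@H]1[C@H](CC[C@@]1(C)O)[C@@]2(C)CO2 | intermediate
15 | dibenzyl malonate | O=C(CC(=O)OCc1ccccc1)OCc1ccccc1 | starting material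
16 | dibenzyl malonate alkylated at C7, oxirane intact | O=C(OCc3ccccc3)C(C(=O)OCc4ccccc4)C[C@H]1[C@H](CC[C@@]1(C)O)[C@@]2(C)CO2 | intermediate (not isolated)
17 | spiro hydroxy diester (cis-hydrindane, gem-dibenzyl ester at C5) | O=C(OCc3ccccc3)C4(C(=O)OCc5ccccc5)C[C@H]1[C@H](CC[C@@]1(C)O)[C@](C)(O)C4 | intermediate (not isolated)
18 | δ-lactone benzyl ester (lactone C5–C(=O)–O12) | O=C(OCc4ccccc4)[C@]2(C[C@H]3[C@H](CC[C@@]3(C)O5)[C@](C)(O)C2)C5=O | intermediate
19 | lactone acid | OC(=O)[C@]2(C[C@H]3[C@H](CC[C@@]3(C)O5)[C@](C)(O)C2)C5=O | intermediate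
20 | S-(2-pyridyl) thioester of 19 | O=C(Sc4ccccn4)[C@]2(C[C@H]3[C@H](CC[C@@]3(C)O5)[C@](C)(O)C2)C5=O | intermediate
21 | 5-bromo-2-methylpent-2-ene | CC(C)=CCCBr | starting material
22 | (4-methylpent-3-enyl)magnesium bromide | CC(C)=CCC[Mg]Br | intermediate (not isolated)
23 | 4-methylpent-3-enyl ketone at C4 | CC(C)=CCCC(=O)[C@]2(C[C@H]3[C@H](CC[C@@]3(C)O5)[C@](C)(O)C2)C5=O | intermediate
24 | 1,3-diketone (C3 epimers/enol) | CC(=O)C(CC=C(C)C)C(=O)[C@]2(C[C@H]3[C@H](CC[C@@]3(C)O5)[C@](C)(O)C2)C5=O | intermediate
25 | spiro-trione (drawn as triketo tautomer; C3 enolisable) | C1C(=O)C(CC=C(C)C)C(=O)[C@]2(C[C@H]3[C@H](CC[C@@]3(C)O)[C@](C)(O)C2)C1=O | intermediate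
26 | (S)-2-methylbutanoic acid | CC[C@H](C)C(=O)O | starting material
27 | enol ester of 25 at O2 | C1=C(OC(=O)[C@@H](C)CC)C(CC=C(C)C)C(=O)[C@]2(C[C@H]3[C@H](CC[C@@]3(C)O)[C@](C)(O)C2)C1=O | intermediate (not isolated)
28 | 1-[(S)-2-methylbutanoyl] spiro-trione (C3–H, prenyl) | CC[C@H](C)C(=O)C1=C(O)C(CC=C(C)C)C(=O)[C@]2(C[C@H]3[C@H](CC[C@@]3(C)O)[C@](C)(O)C2)C1=O | intermediate
29 | target | CC[C@H](C)C(=O)C1=C(O)[C@@](C)(CC=C(C)C)C(=O)[C@]2(C[C@H]3[C@H](CC[C@@]3(C)O)[C@](C)(O)C2)C1=O | target

**Step count**

Total: 16 steps. Longest linear sequence: 16 steps (1 → 29).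

**Steps most likely to fail**

Step 16. The methyl group may enter C3 with little facial preference, or from the face cis to C14, because the bias comes only from the remote C13 methyl. The fallback swaps the order in which the two C3 substituents are introduced, so a bias that is the reverse of the one argued then gives the target epimer. It sets out from 20: ethylmagnesium bromide at −78 °C gives the ethyl ketone F1; C-acetylation as in step 13 gives the 3-methyl 1,3-diketone F2; LDA closes the ring as in step 14 to the 3-methyl spiro-trione F3; acylation with 26 as in step 15 gives the 1-acyl-3-methyl trione F4; C-prenylation of F4 with prenyl bromide and NaOMe in MeOH then returns to the route at 29.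

Step 9. Three processes may interfere: the alkoxide set free by a premature intermolecular oxirane opening may close a tetrahydrofuran onto C7, the C12 alkoxide may compete for C14 if base is in excess, or the ring-closing oxirane opening by the hindered tertiary malonate carbanion may stall. The fallback reverses the order of the two C–C bond formations with C7 masked. It sets out from 13: TBSCl/imidazole gives the C7 silyl ether F5; sodium dibenzyl malonate (from 15 and NaH) opens the oxirane at C14 and the C13 alkoxide lactonises at once to the benzyl α-carboxylate γ-lactone F6; fluoride frees the C7 alcohol F7; Appel iodination gives the iodide F8; Cs2CO3 in DMF closes the cyclohexane by intramolecular C-alkylation to the bridged γ-lactone benzyl ester F9, in which the lactone tether fixes C5; equilibration with catalytic DBU then moves the lactone from O13 to O12, in line with Assumption 2, returning to the route at 18.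

Step 7. Site selectivity between the two primary hydroxyls may be lost; sulfonylation at C7 would be followed by tetrahydrofuran closure from O13. The fallback differentiates the hydroxyls by steric protection instead of catalyst direction. It sets out from 11: TBDPSCl/imidazole at low temperature silylates the less hindered C7 hydroxyl (C14–OH is neopentyl) to give the silyl triol F10; TsCl/pyridine sulfonylates the only remaining primary hydroxyl to give the tosylate F11; K2CO3/MeOH closes the oxirane to the silylated epoxide F12; buffered TBAF removes the silyl group, returning to the route at 13.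

**Further compounds**

F1 | step 16 | ethyl ketone at C4 (lactone intact) | CCC(=O)[C@]2(C[C@H]3[C@H](CC[C@@]3(C)O5)[C@](C)(O)C2)C5=O
F2 | step 16 | 3-methyl 1,3-diketone | CC(=O)C(C)C(=O)[C@]2(C[C@H]3[C@H](CC[C@@]3(C)O5)[C@](C)(O)C2)C5=O
F3 | step 16 | 3-methyl spiro-trione | C1C(=O)C(C)C(=O)[C@]2(C[C@H]3[C@H](CC[C@@]3(C)O)[C@](C)(O)C2)C1=O
F4 | step 16 | 1-[(S)-2-methylbutanoyl]-3-methyl spiro-trione | CC[C@H](C)C(=O)C1=C(O)C(C)C(=O)[C@]2(C[C@H]3[C@H](CC[C@@]3(C)O)[C@](C)(O)C2)C1=O
F5 | step 9 | C7 tert-butyldimethylsilyl ether of 13 | CC(C)(C)[Si](C)(C)OC[C@H]1[C@H](CC[C@@]1(C)O)[C@@]2(C)CO2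
F6 | step 9 | benzyl α-carboxylate γ-lactone to O13, C7–OTBS | CC(C)(C)[Si](C)(C)OC[C@H]1[C@H](CC[C@@]1(C)O)[C@@]2(C)CC(C(=O)OCc3ccccc3)C(=O)O2
F7 | step 9 | C7 alcohol of F6 | OC[C@H]1[C@H](CC[C@@]1(C)O)[C@@]2(C)CC(C(=O)OCc3ccccc3)C(=O)O2
F8 | step 9 | C7 iodide of F7 | IC[C@H]1[C@H](CC[C@@]1(C)O)[C@@]2(C)CC(C(=O)OCc3ccccc3)C(=O)O2
F9 | step 9 | bridged γ-lactone benzyl ester (lactone C5–C(=O)–O13) | O=C(OCc4ccccc4)[C@]2(C[C@H]3[C@H](CC[C@@]3(C)O)[C@](C)(O5)C2)C5=O
F10 | step 7 | C7 tert-butyldiphenylsilyl ether of 11 | CC(C)(C)[Si](OC[C@H]1[C@H](CC[C@@]1(C)O)[C@](CO)(C)O)(c2ccccc2)c3ccccc3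
F11 | step 7 | C14 tosylate of F10 | CC(C)(C)[Si](OC[C@H]1[C@H](CC[C@@]1(C)O)[C@](COS(=O)(=O)c4ccc(C)cc4)(C)O)(c2ccccc2)c3ccccc3
F12 | step 7 | C7-silylated epoxide | CC(C)(C)[Si](OC[C@H]1[C@H](CC[C@@]1(C)O)[C@@]4(C)CO4)(c2ccccc2)c3ccccc3
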